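**Retrosynthetic overview**
- The malate ester C–O bond is cut last: the target comes from a 12-hydroxy lactone diacid and (R)-malic acid, through regioselective opening of O-trifluoroacetyl malic anhydride.
- The lactone diacid comes from a butenolide aldehyde by CHO → CO2H oxidation, then one hydrogenation that saturates the ring and removes both benzyl groups.
- Key C–C disconnection: the bond between the quaternary lactone carbon and the side-chain CH. The α-carbon of 12-(benzyloxy)dodecanal is made electrophilic as an enamine radical cation (an enolonium equivalent) and joined to the nucleophilic ester-bearing carbon of a 5-silyloxy-2-furoate, so two normally nucleophilic α-carbons are coupled and both stereocentres arise in this step.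
- Rings: the five-membered ring is never closed by cyclisation. It is carried in from benzyl furan-2-carboxylate (furan → silyloxyfuran → butenolide → γ-lactone); the only ring closed is the transient malic anhydride in the last step.
- Fragments: the furan from benzyl furan-2-carboxylate (C–H borylation/oxidation, silylation); the aldehyde from dodecane-1,12-diol.

Assumption: the target is made exactly as drawn, (S) at the lactone carbon, (R) at the side-chain CH and (R) in the malate unit; benzyl furan-2-carboxylate, dodecane-1,12-diol, (R)-malic acid and the (2S,5S)-imidazolidinone catalyst are bought.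

**Step 1**
Reactants: 1 benzyl furan-2-carboxylate
Product: 3 benzyl 5-oxo-4,5-dihydrofuran-2-carboxylate, via furyl boronate 2 (not isolated)
Conditions: [Ir(OMe)(cod)]2 (1.5 mol%), 4,4'-di-tert-butyl-2,2'-bipyridine (3 mol%), B2pin2 (1.0 equiv), THF, rt; then 2KHSO5·KHSO4·K2SO4 (1.05 equiv KHSO5), acetone/H2O, 0 °C, 10 min
Reagents that add atoms: potassium peroxymonosulfate KHSO5, [K+].[O-]S(=O)(=O)OO (the oxygen at C5 of 3); bis(pinacolato)diboron, CC1(C)OB(OC1(C)C)B1OC(C)(C)C(C)(C)O1 (boron and pinacol of 2 only, none of it remains in 3)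
Why: Iridium-catalysed C–H borylation takes the most reactive heteroaryl C–H (C5, next to the ring oxygen and remote from the ester) at room temperature, where the benzyl ring is left alone, and oxidative C–B cleavage with KHSO5 gives the 5-hydroxyfuran, which tautomerises by protonation at C3 to enol lactone 3 (one-pot borylation/oxidation; any 2,5-dihydro tautomer converges in step 2).

**Step 2**
Reactants: 3 benzyl 5-oxo-4,5-dihydrofuran-2-carboxylate
Product: 4 benzyl 5-{[tri(propan-2-yl)silyl]oxy}furan-2-carboxylate
Conditions: iPr3SiOTf (1.1 equiv), Et3N (1.5 equiv), CH2Cl2, 0 °C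
Reagents that add atoms: triisopropylsilyl trifluoromethanesulfonate, CC(C)[Si](OS(=O)(=O)C(F)(F)F)(C(C)C)C(C)C
Why: Soft enolisation, in which Et3N removes the acidic C4 proton and the aromatic furanolate is O-silylated, is the standard butenolide-to-2-silyloxyfuran conversion, and the bulky silyl group makes 4 stable to water and chromatography.

**Step 3**
Reactants: 5 dodecane-1,12-diol
Product: 6 12-(benzyloxy)dodecan-1-ol
Conditions: 5 (3 equiv), NaH (1.0 equiv), BnBr (1.0 equiv), n-Bu4NI (cat.), THF/DMF, 0 °C → rt
Reagents that add atoms: benzyl bromide, BrCc1ccccc1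
Why: Williamson ether synthesis, in which a threefold excess of diol over one equivalent of base makes the mono-ether the main product and the unreacted diol is recovered.

**Step 4**
Reactants: 6 12-(benzyloxy)dodecan-1-ol
Product: 7 12-(benzyloxy)dodecanal
Conditions: TEMPO (1 mol%), KBr (10 mol%), NaOCl (1.1 equiv), NaHCO3, CH2Cl2/H2O, 0 °C
Reagents that add atoms: none
Why: Anelli (oxoammonium) oxidation stops cleanly at the aldehyde in the two-phase system and does not touch the benzyl ether.

**Step 5 (key step)**
Reactants: 7 12-(benzyloxy)dodecanal (1 equiv); 4 benzyl 5-{[tri(propan-2-yl)silyl]oxy}furan-2-carboxylate (2 equiv)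
Product: 8 benzyl (2S)-2-[(2R)-12-(benzyloxy)-1-oxododecan-2-yl]-5-oxo-2,5-dihydrofuran-2-carboxylate
Conditions: (2S,5S)-5-benzyl-2-tert-butyl-3-methylimidazolidin-4-one·CF3CO2H (20 mol%), (NH4)2Ce(NO3)6 (2.2 equiv), NaHCO3 (2 equiv), H2O (2 equiv), DME, −20 °C, 24 h; crude 8 taken straight into step 6
Reagents that add atoms: none
Why: Proposed new method: 7 condenses with the amine to an enamine that (NH4)2Ce(NO3)6 oxidises to a 3π-electron radical cation, an enolonium equivalent with an electrophilic α-carbon, which is trapped at the ester-bearing C5 of the electron-rich furan 4 (addition there leaves an allyl radical flanked by two oxygens), after which a second one-electron oxidation and loss of the silyl group unveil the butenolide; the closest known reactions are the SOMO-activated α-enolation of aldehydes with enolsilanes and the organocatalytic Mukaiyama–Michael addition of 5-alkoxycarbonyl-2-silyloxyfurans, which builds the same quaternary centre; the (2S,5S) catalyst exposes the Si face of the radical cation and so sets the aldehyde α-carbon as (R), and the furan is expected to approach in an open staggered transition state with its ring C4–H anti to the α-hydrogen and its ester anti to the bulky iminium arm, that is through the Si face of C5, which sets the quaternary carbon as (S) — this second selectivity is a steric argument, not a precedent.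

**Step 6**
Reactants: 8 benzyl (2S)-2-[(2R)-12-(benzyloxy)-1-oxododecan-2-yl]-5-oxo-2,5-dihydrofuran-2-carboxylate
Product: 9 (2R)-12-(benzyloxy)-2-[(2S)-2-(benzyloxycarbonyl)-5-oxo-2,5-dihydrofuran-2-yl]dodecanoic acid
Conditions: NaClO2, NaH2PO4, 2-methylbut-2-ene, t-BuOH/H2O, 0 °C → rt; chromatography to remove the minor diastereomer
Reagents that add atoms: sodium chlorite, [Na+].[O-]Cl=O
Why: Pinnick oxidation converts the hindered, epimerisable α-branched aldehyde to the acid under buffered non-enolising conditions, with 2-methylbut-2-ene removing HOCl so that the butenolide alkene and the benzyl ether survive and the (R) centre is kept.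

**Step 7**
Reactants: 9 (2R)-12-(benzyloxy)-2-[(2S)-2-(benzyloxycarbonyl)-5-oxo-2,5-dihydrofuran-2-yl]dodecanoic acid
Product: 10 (2S)-2-[(1R)-1-carboxy-11-hydroxyundecyl]-5-oxotetrahydrofuran-2-carboxylic acid
Conditions: H2 (1 atm), 10% Pd/C, THF, rt; recrystallise
Reagents that add atoms: none
Why: Heterogeneous hydrogenation saturates the butenolide C=C and hydrogenolysis removes the benzyl ester and the benzyl ether in the same operation without touching either stereocentre, and crystallisation of the diacid removes residual minor diastereomer and enantiomer.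

**Step 8**
Reactants: 10 (2S)-2-[(1R)-1-carboxy-11-hydroxyundecyl]-5-oxotetrahydrofuran-2-carboxylic acid; 11 (R)-malic acid (3 equiv)
Product: 14 (2S)-2-[(1R)-1-carboxy-11-{[(2R)-3-carboxy-2-hydroxypropanoyl]oxy}undecyl]-5-oxotetrahydrofuran-2-carboxylic acid (CNP0457473.2), via trifluoroacetyl malic anhydride 12 (not isolated), via trifluoroacetylated ester 13 (not isolated)
Conditions: 11, (CF3CO)2O, 0 °C → rt, then evaporate; add 10, THF, rt, 12 h; then H2O, rt; reversed-phase chromatography
Reagents that add atoms: trifluoroacetic anhydride, O=C(OC(=O)C(F)(F)F)C(F)(F)F (its CF3CO group sits in 12 and 13 only and is gone in 14)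
Why: (CF3CO)2O turns malic acid into its O-trifluoroacetyl cyclic anhydride, the primary alcohol of 10 opens it without base at the more electrophilic carbonyl next to the trifluoroacetoxy-bearing carbon (regioselective anhydride alcoholysis, the known route to 1-monoesters of malic acid) while the free carboxylic acids of 10 stay inert, and water then hydrolyses the labile trifluoroacetate and the excess anhydride with the malate centre remaining (R).

**Compound list**
1 | benzyl furan-2-carboxylate | O=C(OCc1ccccc1)c1ccco1 | starting material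
2 | benzyl 5-(4,4,5,5-tetramethyl-1,3,2-dioxaborolan-2-yl)furan-2-carboxylate | CC1(C)OB(OC1(C)C)c1ccc(C(=O)OCc2ccccc2)o1 | intermediate (not isolated)
3 | benzyl 5-oxo-4,5-dihydrofuran-2-carboxylate | O=C1CC=C(C(=O)OCc2ccccc2)O1 | intermediate
4 | benzyl 5-{[tri(propan-2-yl)silyl]oxy}furan-2-carboxylate | CC(C)[Si](Oc1ccc(C(=O)OCc2ccccc2)o1)(C(C)C)C(C)C | intermediate
5 | dodecane-1,12-diol | OCCCCCCCCCCCCO | starting material
6 | 12-(benzyloxy)dodecan-1-ol | OCCCCCCCCCCCCOCc1ccccc1 | intermediate
7 | 12-(benzyloxy)dodecanal | O=CCCCCCCCCCCCOCc1ccccc1 | intermediate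
8 | benzyl (2S)-2-[(2R)-12-(benzyloxy)-1-oxododecan-2-yl]-5-oxo-2,5-dihydrofuran-2-carboxylate | c1ccccc1COCCCCCCCCCC[C@@H](C=O)[C@]1(C(=O)OCc2ccccc2)C=CC(=O)O1 | intermediate
9 | (2R)-12-(benzyloxy)-2-[(2S)-2-(benzyloxycarbonyl)-5-oxo-2,5-dihydrofuran-2-yl]dodecanoic acid | c1ccccc1COCCCCCCCCCC[C@@H](C(=O)O)[C@]1(C(=O)OCc2ccccc2)C=CC(=O)O1 | intermediate
10 | (2S)-2-[(1R)-1-carboxy-11-hydroxyundecyl]-5-oxotetrahydrofuran-2-carboxylic acid | OCCCCCCCCCC[C@@H](C(=O)O)[C@]1(C(=O)O)CCC(=O)O1 | intermediate
11 | (R)-malic acid, (2R)-2-hydroxybutanedioic acid | O=C(O)C[C@@H](O)C(=O)O | starting material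
12 | (3R)-2,5-dioxotetrahydrofuran-3-yl trifluoroacetate | O=C1C[C@@H](OC(=O)C(F)(F)F)C(=O)O1 | intermediate (not isolated)
13 | (3R)-4-({(11R)-11-carboxy-11-[(2S)-2-carboxy-5-oxotetrahydrofuran-2-yl]undecyl}oxy)-4-oxo-3-(trifluoroacetoxy)butanoic acid | O=C(O)C[C@@H](OC(=O)C(F)(F)F)C(=O)OCCCCCCCCCC[C@@H](C(=O)O)[C@]1(C(=O)O)CCC(=O)O1 | intermediate (not isolated)
14 | (2S)-2-[(1R)-1-carboxy-11-{[(2R)-3-carboxy-2-hydroxypropanoyl]oxy}undecyl]-5-oxotetrahydrofuran-2-carboxylic acid | O=C(O)C[C@@H](O)C(=O)OCCCCCCCCCC[C@@H](C(=O)O)[C@]1(C(=O)O)CCC(=O)O1 | target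

**Step count**
Total steps: 8. Longest linear sequence: 6 (steps 3, 4, 5, 6, 7, 8 from dodecane-1,12-diol; the furan branch, steps 1, 2, 5, 6, 7, 8, is equally long).

**The three steps most likely to fail**

Step 5 (the oxidative coupling; the risks are attack at C3 of the furan, direct oxidation of the furan, and a low diastereomer ratio at the quaternary carbon). The fallback sets out from 4 and comes back at 10. The coupling is replaced by a conjugate addition with normal polarity at the furan. Under iminium catalysis with the same (2S,5S)-imidazolidinone (2,4-dinitrobenzoic acid salt, CH2Cl2/H2O, −40 °C), 4 adds to tert-butyl (E)-4-oxobut-2-enoate. This Mukaiyama–Michael reaction is a known way to this quaternary centre, and the silyl group, acid and solvent steer the syn/anti ratio. It gives benzyl (2S)-2-[(2R)-1-(tert-butoxy)-1,4-dioxobutan-2-yl]-5-oxo-2,5-dihydrofuran-2-carboxylate F1. The chain is then added by a Wittig reaction: (8-hydroxyoctyl)triphenylphosphonium bromide F2, made from 8-bromooctan-1-ol and PPh3, is deprotonated twice with NaN(SiMe3)2 in THF at −78 °C and condensed with F1. This gives benzyl (2S)-2-[(2R,4Z)-1-(tert-butoxy)-12-hydroxy-1-oxododec-4-en-2-yl]-5-oxo-2,5-dihydrofuran-2-carboxylate F3. H2 over Pd/C saturates both double bonds and removes the benzyl ester, giving (2S)-2-[(2R)-1-(tert-butoxy)-12-hydroxy-1-oxododecan-2-yl]-5-oxotetrahydrofuran-2-carboxylic acid F4. CF3CO2H in CH2Cl2 cleaves the tert-butyl ester and delivers 10.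

Step 8 (acylation of a free hydroxy diacid; the risks are incomplete regioselectivity at the anhydride and a difficult separation). The fallback sets out from 10 and comes back at 14. The ester C–O bond is made by displacement at the chain carbon instead of acylation at the malate carbonyl, so the regiochemistry is fixed by a protecting group. BnBr and Cs2CO3 in DMF convert 10 into benzyl (2S)-2-[(2R)-1-(benzyloxy)-12-hydroxy-1-oxododecan-2-yl]-5-oxotetrahydrofuran-2-carboxylate F5. MsCl and Et3N turn its alcohol into benzyl (2S)-2-{(2R)-1-(benzyloxy)-12-[(methylsulfonyl)oxy]-1-oxododecan-2-yl}-5-oxotetrahydrofuran-2-carboxylate F6. Separately, D-aspartic acid 4-benzyl ester is diazotised with NaNO2 in aqueous H2SO4 (retention) to give (2R)-4-(benzyloxy)-2-hydroxy-4-oxobutanoic acid F7. The caesium salt of F7 is alkylated by F6 in DMF to give 4-benzyl 1-{(11R)-12-(benzyloxy)-11-[(2S)-2-(benzyloxycarbonyl)-5-oxotetrahydrofuran-2-yl]-12-oxododecyl} (2R)-2-hydroxybutanedioate F8. H2 over Pd/C removes the three benzyl esters and gives 14.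

Step 1 (one-pot borylation/oxidation; the risks are over-oxidation of the hydroxyfuran and hydrolytic opening of the enol lactone). The fallback sets out from 1 and comes back at 8, bypassing 3 and 4. The C–O bond at C5 is made by substitution instead of C–H borylation. NBS in DMF brominates 1 at C5 to give benzyl 5-bromofuran-2-carboxylate F9. NaOCH2Ph in benzyl alcohol/DMF displaces the bromide by addition–elimination on the ester-activated furan (ester exchange is degenerate), giving benzyl 5-(benzyloxy)furan-2-carboxylate F10. This 2-alkoxyfuran takes the place of 4 under the conditions of step 5. The benzyloxy-substituted oxocarbenium ion formed after coupling is hydrolysed by the water present and gives 8 directly.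

**Further compounds**
F1 | step 5 | benzyl (2S)-2-[(2R)-1-(tert-butoxy)-1,4-dioxobutan-2-yl]-5-oxo-2,5-dihydrofuran-2-carboxylate | O=CC[C@@H](C(=O)OC(C)(C)C)[C@]1(C(=O)OCc2ccccc2)C=CC(=O)O1
F2 | step 5 | (8-hydroxyoctyl)triphenylphosphonium bromide | [Br-].OCCCCCCCC[P+](c1ccccc1)(c1ccccc1)c1ccccc1
F3 | step 5 | benzyl (2S)-2-[(2R,4Z)-1-(tert-butoxy)-12-hydroxy-1-oxododec-4-en-2-yl]-5-oxo-2,5-dihydrofuran-2-carboxylate | OCCCCCCC/C=C\C[C@@H](C(=O)OC(C)(C)C)[C@]1(C(=O)OCc2ccccc2)C=CC(=O)O1
F4 | step 5 | (2S)-2-[(2R)-1-(tert-butoxy)-12-hydroxy-1-oxododecan-2-yl]-5-oxotetrahydrofuran-2-carboxylic acid | OCCCCCCCCCC[C@@H](C(=O)OC(C)(C)C)[C@]1(C(=O)O)CCC(=O)O1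
F5 | step 8 | benzyl (2S)-2-[(2R)-1-(benzyloxy)-12-hydroxy-1-oxododecan-2-yl]-5-oxotetrahydrofuran-2-carboxylate | OCCCCCCCCCC[C@@H](C(=O)OCc2ccccc2)[C@]1(C(=O)OCc3ccccc3)CCC(=O)O1
F6 | step 8 | benzyl (2S)-2-{(2R)-1-(benzyloxy)-12-[(methylsulfonyl)oxy]-1-oxododecan-2-yl}-5-oxotetrahydrofuran-2-carboxylate | CS(=O)(=O)OCCCCCCCCCC[C@@H](C(=O)OCc2ccccc2)[C@]1(C(=O)OCc3ccccc3)CCC(=O)O1
F7 | step 8 | (2R)-4-(benzyloxy)-2-hydroxy-4-oxobutanoic acid | O=C(OCc1ccccc1)C[C@@H](O)C(=O)O
F8 | step 8 | 4-benzyl 1-{(11R)-12-(benzyloxy)-11-[(2S)-2-(benzyloxycarbonyl)-5-oxotetrahydrofuran-2-yl]-12-oxododecyl} (2R)-2-hydroxybutanedioate | O=C(OCc4ccccc4)C[C@@H](O)C(=O)OCCCCCCCCCC[C@@H](C(=O)OCc2ccccc2)[C@]1(C(=O)OCc3ccccc3)CCC(=O)O1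
F9 | step 1 | benzyl 5-bromofuran-2-carboxylate | O=C(OCc1ccccc1)c1ccc(Br)o1
F10 | step 1 | benzyl 5-(benzyloxy)furan-2-carboxylate | O=C(OCc1ccccc1)c1ccc(OCc2ccccc2)o1
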